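**Plan**
- Retrosynthesis: the two C4–C6 interflavanyl bonds are cut first (upper–middle, then middle–lower). This reduces the trimer to three copies of one monomer, tri-O-benzyl teracacidin 11, which is cut at O1–C2 and C4a–C4 into phenol 4 and cis-epoxy aldehyde 8.
- Enabling feature: in each pyran ring (O1–C2–C3–C4–C4a–C8a) the ring A phenol oxygen O1 and its only free ortho carbon C4a form a 1,3-O,C-dinucleophile. C2–C3–C4 is the matching 1,3-dielectrophile: C4 is an aldehyde carbon, C2 a p-oxybenzylic epoxide carbon, and the epoxide oxygen becomes the 3-hydroxyl.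
- Forward: rings A and B come from 2,3-dihydroxybenzaldehyde and 4-(benzyloxy)benzaldehyde. A titanium-templated [3+3] annulation closes ring C between them. Monomer 11 is divided into electrophile 13 (4-thioether) and nucleophile 14 (3,4-carbonate). Two silver-promoted C4→C6 couplings add first the middle and then the upper unit; methanolysis and hydrogenolysis finish.
- Stereochemistry: one Jacobsen epoxidation of the Z-cinnamate sets C3 directly and C2 through invertive epoxide opening (2,3-cis). The lower C4 arises by Felkin–Anh addition (3,4-cis). Both interflavanyl C4 centres arise by attack trans to the 3-acetoxy group (4β).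

Key step: step 6

Remark: flavan numbering (O1, C2, C3, C4, C4a, C5–C8, C8a) is used for every chroman unit. The target is read as epioritin-(4β→6)-epioritin-(4β→6)-epioritin-4α-ol, where epioritin is (2R,3R)-2-(4-hydroxyphenyl)chroman-3,7,8-triol, 4β means trans and 4α means cis to the 3-hydroxyl, and all C2 centres are R. The SMILES are authoritative for configuration.

**Step 1**
Reactants: 1 2,3-dihydroxybenzaldehyde
Product: 2 2,3-bis(benzyloxy)benzaldehyde
Conditions: BnBr (2.3 equiv), K2CO3, DMF, 60 °C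
Reagents that add atoms: benzyl bromide, BrCc1ccccc1
Why: Williamson ether synthesis on both phenols, the aldehyde being inert to carbonate.

**Step 2**
Reactants: 2 2,3-bis(benzyloxy)benzaldehyde
Product: 4 2,3-bis(benzyloxy)phenol, via aryl formate 3 (not isolated)
Conditions: mCPBA, CH2Cl2, 25 °C; aq. NaHCO3 wash; then K2CO3 (0.2 equiv), MeOH, 25 °C
Reagents that add atoms: 3-chloroperoxybenzoic acid (mCPBA), OOC(=O)c1cccc(Cl)c1
Why: Baeyer–Villiger (Dakin-type) oxidation in which the electron-rich ortho-alkoxyaryl group migrates, followed by methanolysis of the formate.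

**Step 3**
Reactants: 5 4-(benzyloxy)benzaldehyde
Product: 6 ethyl (Z)-3-[4-(benzyloxy)phenyl]prop-2-enoate
Conditions: ethyl 2-(diphenoxyphosphoryl)acetate, NaH, THF, −78 to 0 °C
Reagents that add atoms: ethyl 2-(diphenoxyphosphoryl)acetate, CCOC(=O)CP(=O)(Oc1ccccc1)Oc1ccccc1
Why: Ando-type Z-selective Horner–Wadsworth–Emmons olefination, the diaryl phosphonate collapsing rapidly from the kinetic syn adduct.

**Step 4**
Reactants: 6 ethyl (Z)-3-[4-(benzyloxy)phenyl]prop-2-enoate
Product: 7 ethyl (2S,3S)-3-[4-(benzyloxy)phenyl]oxirane-2-carboxylate (cis)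
Conditions: (S,S)-(salen)MnCl (6 mol%; salen = N,N'-bis(3,5-di-tert-butylsalicylidene)-1,2-cyclohexanediamine dianion), 4-phenylpyridine N-oxide (0.25 equiv), aq. NaOCl (pH 11.3), CH2Cl2, 4 °C
Reagents that add atoms: sodium hypochlorite, [Na+].[O-]Cl
Why: Jacobsen–Katsuki epoxidation of a cis-cinnamate ester, where side-on approach to the (S,S) catalyst should give the 2S,3S cis-epoxide by analogy with the known facial sense for cis-cinnamates and the N-oxide additive limits leakage to the trans-epoxide.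

**Step 5**
Reactants: 7 ethyl (2S,3S)-3-[4-(benzyloxy)phenyl]oxirane-2-carboxylate (cis)
Product: 8 (2S,3S)-3-[4-(benzyloxy)phenyl]oxirane-2-carbaldehyde (cis)
Conditions: iBu2AlH (1.05 equiv), toluene, −78 °C; aq. Rochelle salt; used crude
Reagents that add atoms: none
Why: partial reduction of an α-oxygenated ester through the chelated tetrahedral aluminate at −78 °C, with no bond to a stereocentre broken.

**Step 6**
Reactants: 4 2,3-bis(benzyloxy)phenol; 8 (2S,3S)-3-[4-(benzyloxy)phenyl]oxirane-2-carbaldehyde (cis)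
Product: 11 (2R,3R,4R)-7,8-bis(benzyloxy)-2-[4-(benzyloxy)phenyl]-3,4-dihydro-2H-chromene-3,4-diol (tri-O-benzyl teracacidin), via titanium phenoxide 9 (not isolated), via epoxy carbinol 10 (not isolated)
Conditions: 4, Ti(OiPr)4 (1.05 equiv), toluene, 25 °C, iPrOH removed in vacuo; then 8, CH2Cl2, −30 to 25 °C; aq. Rochelle salt
Reagents that add atoms: none
Why: Proposed new method: the aryloxytitanium triisopropoxide 9 binds the aldehyde of 8 at tetravalent titanium and delivers its only free ortho carbon (the future C4a) through a six-membered cyclic transition state to give the titanium-bound epoxy carbinol 10, after which the titanium alkoxide on C4 activates the neighbouring epoxide and the phenol oxygen opens it at the benzylic carbon (the future C2), so that C4a–C4 and O1–C2 are made in one flask as a formal [3+3] annulation. The closest known reaction types are the ortho-specific hydroxyalkylation of magnesium and titanium phenoxides with α-oxygenated aldehydes, the Ti(OiPr)4-mediated opening of 2,3-epoxy alcohols at the carbon remote from the carbinol, and the phenol/aryl-epoxide cyclisation used for flavan-3-ols; their union on an epoxy aldehyde is not known. The pyran ring closes in the 6-endo-tet mode at the epoxide, preferred over 5-exo attack at C3 because the p-benzyloxyphenyl group loosens the C2–O bond and because titanium held on the C4 oxygen steers attack to the distal carbon. C3 keeps the configuration of the epoxide, C2 is set by inversion at the cis-epoxide carbon (hence 2,3-cis, 2R), and C4 is set by Felkin–Anh/Cornforth addition anti to the epoxide C–O on the aldehyde face not covered by the cis aryl group, the non-chelating Ti(OiPr)3 centre giving the anti (3,4-cis, 4R) carbinol. The step needs ortho over para C-alkylation, secured by the metal template and by the 2-benzyloxy group that blocks the second ortho position, and invertive opening over ionisation at C2, secured by low temperature and the absence of protic or strong Lewis acid.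

**Step 7**
Reactants: 11 tri-O-benzyl teracacidin
Product: 12 (2R,3S,4S)-4-(benzylsulfanyl)-7,8-bis(benzyloxy)-2-[4-(benzyloxy)phenyl]-3,4-dihydro-2H-chromen-3-ol (2,3-cis-3,4-trans)
Conditions: BnSH (5 equiv), BF3·OEt2 (0.3 equiv), CH2Cl2, −40 to −10 °C
Reagents that add atoms: phenylmethanethiol, SCc1ccccc1
Why: acid-catalysed thiolysis of a flavan-3,4-diol, in which the C4 cation stabilised by O1 and the 7-benzyloxy group is captured by excess thiol on the face away from the 3-hydroxyl and 2-aryl group (4β), faster than by C6 of a second molecule.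

**Step 8**
Reactants: 12 4β-benzylsulfanyl flavan-3-ol
Product: 13 (2R,3S,4S)-4-(benzylsulfanyl)-7,8-bis(benzyloxy)-2-[4-(benzyloxy)phenyl]-3,4-dihydro-2H-chromen-3-yl acetate
Conditions: Ac2O, pyridine, DMAP (cat.), CH2Cl2, 25 °C
Reagents that add atoms: acetic anhydride, CC(=O)OC(C)=O
Why: standard acylation that removes the 3-hydroxyl as a competing oxygen nucleophile and installs a participating group for the couplings.

**Step 9**
Reactants: 11 tri-O-benzyl teracacidin
Product: 14 (2R,3S,4R)-7,8-bis(benzyloxy)-2-[4-(benzyloxy)phenyl]-3,4-dihydro-2H-chromene-3,4-diyl carbonate (all-cis cyclic carbonate of 11; geometry unchanged)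
Conditions: CDI (1.5 equiv), DMAP (cat.), THF, 25 to 45 °C
Reagents that add atoms: 1,1'-carbonyldiimidazole, O=C(n1ccnc1)n1ccnc1
Why: cyclic carbonate formation from a cis-1,2-diol under non-acidic conditions, which masks both hydroxyls against O-alkylation and holds the benzylic C4–O bond in a ring that does not ionise under thiophilic activation.

**Step 10**
Reactants: 13 thioether acetate (1 equiv); 14 cyclic carbonate (3 equiv)
Product: 15 hexa-O-benzyl-epioritin-(4β→6)-epioritin-4α-ol 3-O-acetate (upper unit) 3,4-O-carbonate (lower unit)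
Conditions: AgBF4 (2 equiv), 2,6-di-tert-butyl-4-methylpyridine (2 equiv), 4 Å molecular sieves, CH2Cl2, −20 to 0 °C, slow addition of 13; excess 14 recovered
Reagents that add atoms: none
Why: thiophilic activation of a flavan-4-yl thioether by monovalent silver followed by Friedel–Crafts alkylation at C6 of 14 (para to O1, ortho to the 7-benzyloxy group, C5 being shielded by the peri C4 substituent), with the 3-acetoxy group covering the α face so that the aryl group enters trans to it (4β) and the hindered base keeping the carbonate intact.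

**Step 11**
Reactants: 13 thioether acetate (1 equiv); 15 protected dimer (2 equiv)
Product: 16 nona-O-benzyl-epioritin-(4β→6)-epioritin-(4β→6)-epioritin-4α-ol 3-O-acetate (upper and middle units) 3,4-O-carbonate (lower unit)
Conditions: AgBF4 (2 equiv), 2,6-di-tert-butyl-4-methylpyridine (2 equiv), 4 Å molecular sieves, CH2Cl2, −20 to 0 °C, slow addition of 13; excess 15 recovered
Reagents that add atoms: none
Why: the same silver-promoted interflavanyl coupling, for which C6 of the upper unit of 15 is the only unhindered activated arene position and the new C4 centre is again set trans to the 3-acetoxy group (4β).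

**Step 12**
Reactants: 16 protected trimer
Product: 17 nona-O-benzyl-epioritin-(4β→6)-epioritin-(4β→6)-epioritin-4α-ol
Conditions: K2CO3 (0.5 equiv), MeOH/THF (1:1), 25 °C
Reagents that add atoms: none
Why: base-catalysed transesterification removes both acetates and the cyclic carbonate without touching any stereocentre, and since all phenols are benzylated no quinone methide pathway is open at the lower C4.

**Step 13**
Reactants: 17 nona-O-benzyl trimer
Product: 18 epioritin-(4β→6)-epioritin-(4β→6)-epioritin-4α-ol (CNP0140823.1)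
Conditions: H2 (1 atm), Pd(OH)2/C, EtOAc/MeOH, 25 °C, stopped once the benzyl groups are consumed; filtration under argon, Sephadex LH-20
Reagents that add atoms: none
Why: hydrogenolysis of aryl benzyl ethers in neutral medium, under which a secondary benzylic alcohol and the doubly benzylic interflavanyl C–C bonds should persist.

**Compound list**
1 | 2,3-dihydroxybenzaldehyde | O=Cc1cccc(O)c1O | starting material
2 | 2,3-bis(benzyloxy)benzaldehyde | O=Cc1cccc(OCc2ccccc2)c1OCc1ccccc1 | intermediate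
3 | 2,3-bis(benzyloxy)phenyl formate | O=COc1cccc(OCc2ccccc2)c1OCc1ccccc1 | intermediate (not isolated)
4 | 2,3-bis(benzyloxy)phenol | Oc1cccc(OCc2ccccc2)c1OCc1ccccc1 | intermediate
5 | 4-(benzyloxy)benzaldehyde | O=Cc1ccc(OCc2ccccc2)cc1 | starting material
6 | ethyl (Z)-3-[4-(benzyloxy)phenyl]prop-2-enoate | CCOC(=O)/C=C\c1ccc(OCc2ccccc2)cc1 | intermediate
7 | ethyl (2S,3S)-3-[4-(benzyloxy)phenyl]oxirane-2-carboxylate (cis) | CCOC(=O)[C@H]1O[C@H]1c1ccc(OCc2ccccc2)cc1 | intermediate
8 | (2S,3S)-3-[4-(benzyloxy)phenyl]oxirane-2-carbaldehyde (cis) | O=C[C@H]1O[C@H]1c1ccc(OCc2ccccc2)cc1 | intermediate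
9 | [2,3-bis(benzyloxy)phenoxy]tri(propan-2-yloxy)titanium | CC(C)O[Ti](OC(C)C)(OC(C)C)Oc1cccc(OCc2ccccc2)c1OCc1ccccc1 | intermediate (not isolated)
10 | 2,3-bis(benzyloxy)-6-{(R)-hydroxy[(2R,3S)-3-(4-benzyloxyphenyl)oxiran-2-yl]methyl}phenol (cis-epoxide, carbinol anti to the epoxide oxygen; present in the flask as its titanium alkoxide) | Oc1c(OCc2ccccc2)c(OCc2ccccc2)ccc1[C@@H](O)[C@H]1O[C@H]1c1ccc(OCc2ccccc2)cc1 | intermediate (not isolated)
11 | (2R,3R,4R)-7,8-bis(benzyloxy)-2-[4-(benzyloxy)phenyl]-3,4-dihydro-2H-chromene-3,4-diol (tri-O-benzyl teracacidin, all-cis) | c1cc2c(c(OCc3ccccc3)c1OCc1ccccc1)O[C@H](c1ccc(OCc3ccccc3)cc1)[C@H](O)[C@@H]2O | intermediate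
12 | (2R,3S,4S)-4-(benzylsulfanyl)-7,8-bis(benzyloxy)-2-[4-(benzyloxy)phenyl]-3,4-dihydro-2H-chromen-3-ol (2,3-cis-3,4-trans) | c1cc2c(c(OCc3ccccc3)c1OCc1ccccc1)O[C@H](c1ccc(OCc3ccccc3)cc1)[C@H](O)[C@H]2SCc1ccccc1 | intermediate
13 | (2R,3S,4S)-4-(benzylsulfanyl)-7,8-bis(benzyloxy)-2-[4-(benzyloxy)phenyl]-3,4-dihydro-2H-chromen-3-yl acetate | c1cc2c(c(OCc3ccccc3)c1OCc1ccccc1)O[C@H](c1ccc(OCc3ccccc3)cc1)[C@H](OC(C)=O)[C@H]2SCc1ccccc1 | intermediate
14 | (2R,3S,4R)-7,8-bis(benzyloxy)-2-[4-(benzyloxy)phenyl]-3,4-dihydro-2H-chromene-3,4-diyl carbonate (all-cis) | c1cc2c(c(OCc3ccccc3)c1OCc1ccccc1)O[C@H](c1ccc(OCc3ccccc3)cc1)[C@@H]3OC(=O)O[C@H]23 | intermediate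
15 | hexa-O-benzyl-epioritin-(4β→6)-epioritin-4α-ol, upper unit 3-O-acetate, lower unit 3,4-O-carbonate (upper unit 2,3-cis-3,4-trans, lower unit all-cis) | c1cc2c(c(OCc3ccccc3)c1OCc1ccccc1)O[C@H](c1ccc(OCc3ccccc3)cc1)[C@H](OC(C)=O)[C@H]2c1cc2c(c(OCc3ccccc3)c1OCc1ccccc1)O[C@H](c1ccc(OCc3ccccc3)cc1)[C@@H]3OC(=O)O[C@H]23 | intermediate
16 | nona-O-benzyl-epioritin-(4β→6)-epioritin-(4β→6)-epioritin-4α-ol, upper and middle units 3-O-acetate, lower unit 3,4-O-carbonate | c1cc2c(c(OCc3ccccc3)c1OCc1ccccc1)O[C@H](c1ccc(OCc3ccccc3)cc1)[C@H](OC(C)=O)[C@H]2c1cc2c(c(OCc3ccccc3)c1OCc1ccccc1)O[C@H](c1ccc(OCc3ccccc3)cc1)[C@H](OC(C)=O)[C@H]2c1cc2c(c(OCc3ccccc3)c1OCc1ccccc1)O[C@H](c1ccc(OCc3ccccc3)cc1)[C@@H]3OC(=O)O[C@H]23 | intermediate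
17 | nona-O-benzyl-epioritin-(4β→6)-epioritin-(4β→6)-epioritin-4α-ol (7,8,4'-tri-O-benzyl on each unit) | c1cc2c(c(OCc3ccccc3)c1OCc1ccccc1)O[C@H](c1ccc(OCc3ccccc3)cc1)[C@H](O)[C@H]2c1cc2c(c(OCc3ccccc3)c1OCc1ccccc1)O[C@H](c1ccc(OCc3ccccc3)cc1)[C@H](O)[C@H]2c1cc2c(c(OCc3ccccc3)c1OCc1ccccc1)O[C@H](c1ccc(OCc3ccccc3)cc1)[C@H](O)[C@@H]2O | intermediate
18 | epioritin-(4β→6)-epioritin-(4β→6)-epioritin-4α-ol (CNP0140823.1) | Oc1ccc([C@H]2Oc3c(ccc(O)c3O)[C@H](c3cc4c(c(O)c3O)O[C@H](c3ccc(O)cc3)[C@H](O)[C@H]4c3cc4c(c(O)c3O)O[C@H](c3ccc(O)cc3)[C@H](O)[C@@H]4O)[C@H]2O)cc1 | target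

**Totals**
Total step count: 13.
Longest linear sequence: 10 steps (5 → 6 → 7 → 8 → 11 → 12 → 13 → 15 → 16 → 17 → 18; steps 3, 4, 5, 6, 7, 8, 10, 11, 12 and 13).

**Steps most likely to fail**

Step 6 (Proposed new method). The risks are:
- ionisation of the p-benzyloxybenzylic epoxide carbon before ring closure, which would erode the 2,3-cis relationship;
- 5-exo closure at C3;
- poor facial selectivity at C4;
- transfer of isopropoxide from titanium to the epoxide.

A C4 epimer would still serve step 7, but step 9 needs the 3,4-cis isomer. The fallback sets out from 4 and 7 and comes back at 11, making the two bonds one after the other by known reactions, oxygen first. The caesium phenoxide of 4 (Cs2CO3, DMF, 40 °C) should open glycidate 7 at its benzylic carbon with inversion to give ethyl (2S,3R)-3-[2,3-bis(benzyloxy)phenoxy]-3-[4-(benzyloxy)phenyl]-2-hydroxypropanoate F1. Silylation (Et3SiCl, imidazole, DMF) gives ethyl (2S,3R)-3-[2,3-bis(benzyloxy)phenoxy]-3-[4-(benzyloxy)phenyl]-2-(triethylsilyloxy)propanoate F2. Reduction with iBu2AlH (toluene, −78 °C) gives (2S,3R)-3-[2,3-bis(benzyloxy)phenoxy]-3-[4-(benzyloxy)phenyl]-2-(triethylsilyloxy)propanal F3. MgBr2·OEt2 (CH2Cl2, −20 °C) should then close the ring by intramolecular Friedel–Crafts hydroxyalkylation at the free position ortho to the aryl ether oxygen; the chelated α-silyloxy aldehyde is expected to give the 3,4-cis carbinol (2R,3R,4R)-7,8-bis(benzyloxy)-2-[4-(benzyloxy)phenyl]-3-(triethylsilyloxy)chroman-4-ol F4. Bu4NF/AcOH (THF, 0 °C) returns 11.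

Step 10 (and step 11, the same reaction). The risks are:
- sluggish C-alkylation by the weakly nucleophilic benzylated pyrogallol-type ring;
- self-condensation of the electrophile through its own C6;
- attack at C5.

The fallback sets out from 11 and comes back at 18, using the more nucleophilic free phenols in the classical unprotected manner. Hydrogenolysis of 11 (H2, Pd(OH)2/C, EtOAc/MeOH) gives (2R,3R,4R)-2-(4-hydroxyphenyl)chromane-3,4,7,8-tetrol (teracacidin) F5. Thiolysis of part of it (BnSH, AcOH, 60 °C) gives (2R,3S,4S)-4-(benzylsulfanyl)-2-(4-hydroxyphenyl)chromane-3,7,8-triol F6. AgBF4 (THF, 0 °C) with excess F5 should give epioritin-(4β→6)-epioritin-4α-ol F7. The same coupling of the thioether with excess dimer should give 18 directly, each product being separated on Sephadex LH-20.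

Step 13. The risks are hydrogenolytic loss of the benzylic 4-hydroxyl of the lower unit while nine benzyl ethers are being removed, or incomplete debenzylation if the reaction is stopped early. The fallback sets out from 17 and comes back at 18, taking the sensitive carbinol through the hydrogenation as a ketone. MnO2 (CH2Cl2, 25 °C) should oxidise the only benzylic secondary alcohol to nona-O-benzyl-epioritin-(4β→6)-epioritin-(4β→6)-[(2R,3S)-3,7,8-trihydroxy-2-(4-hydroxyphenyl)chroman-4-one] F8. Hydrogenolysis (H2, Pd(OH)2/C, EtOAc/MeOH) gives the free phenolic ketone epioritin-(4β→6)-epioritin-(4β→6)-[(2R,3S)-3,7,8-trihydroxy-2-(4-hydroxyphenyl)chroman-4-one] F9. NaBH4 (EtOH, 0 °C) should deliver hydride anti to the axial 3-hydroxyl and give the 3,4-cis diol 18.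

**Further compounds**
F1 | step 6 | ethyl (2S,3R)-3-[2,3-bis(benzyloxy)phenoxy]-3-[4-(benzyloxy)phenyl]-2-hydroxypropanoate | CCOC(=O)[C@@H](O)[C@H](Oc1cccc(OCc2ccccc2)c1OCc1ccccc1)c1ccc(OCc2ccccc2)cc1
F2 | step 6 | ethyl (2S,3R)-3-[2,3-bis(benzyloxy)phenoxy]-3-[4-(benzyloxy)phenyl]-2-(triethylsilyloxy)propanoate | CCOC(=O)[C@@H](O[Si](CC)(CC)CC)[C@H](Oc1cccc(OCc2ccccc2)c1OCc1ccccc1)c1ccc(OCc2ccccc2)cc1
F3 | step 6 | (2S,3R)-3-[2,3-bis(benzyloxy)phenoxy]-3-[4-(benzyloxy)phenyl]-2-(triethylsilyloxy)propanal | O=C[C@@H](O[Si](CC)(CC)CC)[C@H](Oc1cccc(OCc2ccccc2)c1OCc1ccccc1)c1ccc(OCc2ccccc2)cc1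
F4 | step 6 | (2R,3R,4R)-7,8-bis(benzyloxy)-2-[4-(benzyloxy)phenyl]-3-(triethylsilyloxy)chroman-4-ol | c1cc2c(c(OCc3ccccc3)c1OCc1ccccc1)O[C@H](c1ccc(OCc3ccccc3)cc1)[C@H](O[Si](CC)(CC)CC)[C@@H]2O
F5 | step 10 | (2R,3R,4R)-2-(4-hydroxyphenyl)chromane-3,4,7,8-tetrol (teracacidin) | c1cc2c(c(O)c1O)O[C@H](c1ccc(O)cc1)[C@H](O)[C@@H]2O
F6 | step 10 | (2R,3S,4S)-4-(benzylsulfanyl)-2-(4-hydroxyphenyl)chromane-3,7,8-triol | c1cc2c(c(O)c1O)O[C@H](c1ccc(O)cc1)[C@H](O)[C@H]2SCc1ccccc1
F7 | step 10 | epioritin-(4β→6)-epioritin-4α-ol | c1cc2c(c(O)c1O)O[C@H](c1ccc(O)cc1)[C@H](O)[C@H]2c1cc2c(c(O)c1O)O[C@H](c1ccc(O)cc1)[C@H](O)[C@@H]2O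
F8 | step 13 | nona-O-benzyl-epioritin-(4β→6)-epioritin-(4β→6)-[(2R,3S)-3,7,8-trihydroxy-2-(4-hydroxyphenyl)chroman-4-one] | c1cc2c(c(OCc3ccccc3)c1OCc1ccccc1)O[C@H](c1ccc(OCc3ccccc3)cc1)[C@H](O)[C@H]2c1cc2c(c(OCc3ccccc3)c1OCc1ccccc1)O[C@H](c1ccc(OCc3ccccc3)cc1)[C@H](O)[C@H]2c1cc2c(c(OCc3ccccc3)c1OCc1ccccc1)O[C@H](c1ccc(OCc3ccccc3)cc1)[C@H](O)C2=O
F9 | step 13 | epioritin-(4β→6)-epioritin-(4β→6)-[(2R,3S)-3,7,8-trihydroxy-2-(4-hydroxyphenyl)chroman-4-one] | c1cc2c(c(O)c1O)O[C@H](c1ccc(O)cc1)[C@H](O)[C@H]2c1cc2c(c(O)c1O)O[C@H](c1ccc(O)cc1)[C@H](O)[C@H]2c1cc2c(c(O)c1O)O[C@H](c1ccc(O)cc1)[C@H](O)C2=O
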